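**Plan**

1. Cuts, in retrosynthetic order: (a) the bond from ring A carbon C-1' to the cinnamoyl carbonyl carbon; (b) the C-2–aryl bond of the oxane; (c) the C-4–C-3' bond joining oxane and ring A, together with the C-3/C-4 hydrogens; (d) the lactone O-1–C-2 bond and the C-5–C-6 bond. Numbering: oxane O-1, C-2 (hydroxyphenyl), C-4 (ring A), C-6 (arylethyl); ring A C-1' (acyl), C-2'/C-4' (OH), C-3' (oxane), C-5' (H), C-6' (OMe).
2. Forward: the six-membered lactone is closed first (vinylogous aldol, then acylketene lactonisation), ring A is joined at C-4 by Negishi coupling, the ring alkene is hydrogenated, the lactone carbon becomes the C-2 aryl centre (lactol, sulfone, arylzinc), then the cinnamoyl chain is joined to ring A and the five phenols are freed; all four benzene rings are bought.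
3. Stereochemistry: C-6 from a Ti(OiPr)4/BINOL-catalysed Mukaiyama aldol; C-4 relayed from C-6 by hydrogenation anti to the side chain (4,6-cis); C-2 relayed from both by axial attack of an arylzinc on the oxocarbenium ion (2,6-trans and 2,4-trans); the (E)-alkene from a Heck reaction.
4. Enabling feature: in oxane 24, ring A is a 2-alkyl-5-methoxyresorcinol bis(methoxymethyl) ether. Its only two C–H bonds (C-1' and C-5') each lie between the C-6' methoxy oxygen and an acetal oxygen and are exchanged by rotation about the C-3'–C-4 bond. One cooperative ortho-lithiation followed by acylation with a cinnamoyl N-methoxy-N-methylamide can therefore give only one constitution, under basic conditions that spare the acid-labile axial C-2 benzylic ether.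

Key step: step 14

Remark: the target SMILES corresponds to the (2R,4R,6S)-oxane, in which the C-2 aryl group is trans to both the C-4 aryl and the C-6 arylethyl groups, so C-2 is set kinetically and strong acids are avoided once it exists; compounds 1, 4, 12, 20 and 25 are taken as commercial.

**Route**

Step 1
Reactants: 1 methyl 3-(4-hydroxyphenyl)propanoate
Product: 2 methyl 3-[4-(triisopropylsilyloxy)phenyl]propanoate
Conditions: i-Pr3SiCl, imidazole, DMF, rt
Reagents that add atoms: chlorotriisopropylsilane, CC(C)[Si](Cl)(C(C)C)C(C)C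
Why: Imidazole-promoted O-silylation of the phenol gives a bulky aryl silyl ether that does not direct lithiation and should survive the hydride, organometallic and hydrogenation steps ahead.

Step 2
Reactants: 2 methyl 3-[4-(triisopropylsilyloxy)phenyl]propanoate
Product: 3 3-[4-(triisopropylsilyloxy)phenyl]propanal
Conditions: i-Bu2AlH (1.05 equiv), CH2Cl2, −78 °C; then MeOH, aq. potassium sodium tartrate
Reagents that add atoms: none
Why: At −78 °C the ester is reduced by one hydride to a stable aluminium hemiacetal that releases the aldehyde only on work-up (partial ester reduction).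

Step 3
Reactants: 4 2,2,6-trimethyl-4H-1,3-dioxin-4-one
Product: 6 trimethyl[(2,2-dimethyl-6-methylidene-6H-1,3-dioxin-4-yl)oxy]silane, via lithium dienolate 5 (not isolated)
Conditions: LiN(i-Pr)2, THF, −78 °C; then Me3SiCl, −78 °C → rt
Reagents that add atoms: chlorotrimethylsilane, C[Si](C)(C)Cl
Why: Kinetic deprotonation of the C-6 methyl group of the vinylogous ester and O-silylation of the extended enolate give the silyl dienol ether (standard dienolate formation).

Step 4
Reactants: 3 3-[4-(triisopropylsilyloxy)phenyl]propanal; 6 silyl dienol ether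
Product: 8 6-[(2S)-2-hydroxy-4-{4-(triisopropylsilyloxy)phenyl}butyl]-2,2-dimethyl-4H-1,3-dioxin-4-one, via trimethylsilyl ether 7 (not isolated)
Conditions: Ti(OiPr)4 (10 mol%), (R)-BINOL (10 mol%), 4 Å molecular sieves, THF, −78 → −20 °C; then 1 M HCl, THF, 0 °C
Reagents that add atoms: none
Why: Vinylogous Mukaiyama aldol addition under chiral Lewis acid catalysis by the titanium BINOLate, in which the γ-carbon of 6 should add to the Re face of the bound aldehyde to set the (S)-carbinol that becomes C-6, (R)-BINOL being chosen by analogy with related titanium–BINOL carbonyl additions and the antipodal ligand being used should the sense prove opposite.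

Step 5
Reactants: 8 hydroxy dioxinone
Product: 10 (6S)-6-{2-[4-(triisopropylsilyloxy)phenyl]ethyl}oxane-2,4-dione, via acylketene 9 (not isolated)
Conditions: toluene, 110 °C
Reagents that add atoms: none
Why: Thermal retro-hetero-Diels–Alder loss of acetone gives acylketene 9, whose ketene carbon is captured by the δ-hydroxyl to close the six-membered β-keto lactone under neutral conditions that cannot touch the carbinol centre or the silyl ether.

Step 6
Reactants: 10 β-keto lactone
Product: 11 (2S)-6-oxo-2-{2-[4-(triisopropylsilyloxy)phenyl]ethyl}-3,6-dihydro-2H-pyran-4-yl trifluoromethanesulfonate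
Conditions: Tf2O, Et3N, CH2Cl2, −78 °C
Reagents that add atoms: trifluoromethanesulfonic anhydride, O=S(=O)(OS(=O)(=O)C(F)(F)F)C(F)(F)F
Why: O-Sulfonylation of the enol of the cyclic β-keto ester at the C-4 oxygen gives a vinylogous acyl triflate (enol triflate formation), an activated partner for cross-coupling.

Step 7
Reactants: 12 5-methoxybenzene-1,3-diol
Product: 13 1-methoxy-3,5-bis(methoxymethoxy)benzene
Conditions: MeOCH2Cl, i-Pr2NEt, CH2Cl2, 0 °C → rt
Reagents that add atoms: chloromethyl methyl ether, COCCl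
Why: Double O-alkylation of the phenols (Williamson-type etherification) installs two acetal groups that are strong directors for ortho-lithiation and are stable to base, hydride and hydrogenation.

Step 8
Reactants: 13 1-methoxy-3,5-bis(methoxymethoxy)benzene; 11 enol triflate
Product: 16 (6S)-4-[4-methoxy-2,6-bis(methoxymethoxy)phenyl]-6-{2-[4-(triisopropylsilyloxy)phenyl]ethyl}-5,6-dihydro-2H-pyran-2-one, via aryllithium 14 (not isolated), via arylzinc chloride 15 (not isolated)
Conditions: n-BuLi, THF, 0 °C; ZnCl2, THF, 0 °C → rt; then 11, Pd(OAc)2 (5 mol%), SPhos (10 mol%), THF, 50 °C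
Reagents that add atoms: none
Why: Directed ortho-metalation of 13 should occur at the carbon between the two acetal oxygens (the stronger directors, acting together), and after transmetalation the di-ortho-substituted arylzinc couples with the electron-poor enol triflate at zerovalent palladium bearing a bulky biarylphosphine (Negishi coupling), leaving the C-6 centre untouched.

Step 9
Reactants: 16 4-aryl-5,6-dihydropyran-2-one
Product: 17 (4R,6S)-4-[4-methoxy-2,6-bis(methoxymethoxy)phenyl]-6-{2-[4-(triisopropylsilyloxy)phenyl]ethyl}oxan-2-one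
Conditions: H2 (4 atm), 10% Pd/C, EtOAc, rt
Reagents that add atoms: none
Why: Heterogeneous syn-hydrogenation of the trisubstituted enoate should occur on the ring face away from the C-6 side chain, as is general for 4,6-disubstituted 5,6-dihydropyran-2-ones, so the new C-4 hydrogen ends trans and ring A cis to that chain (both equatorial); silyl ethers and acetals are inert and no benzylic C–O bond is present yet.

Step 10
Reactants: 17 cis-lactone
Product: 18 (4R,6S)-4-[4-methoxy-2,6-bis(methoxymethoxy)phenyl]-6-{2-[4-(triisopropylsilyloxy)phenyl]ethyl}oxan-2-ol (both anomers)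
Conditions: i-Bu2AlH (1.1 equiv), CH2Cl2, −78 °C; then MeOH, aq. potassium sodium tartrate
Reagents that add atoms: none
Why: One equivalent of i-Bu2AlH at −78 °C reduces the δ-lactone only to the aluminium hemiacetal, which gives the lactol on work-up; C-4 and C-6 are not epimerisable.

Step 11
Reactants: 18 lactol
Product: 19 (4R,6S)-2-(benzenesulfonyl)-4-[4-methoxy-2,6-bis(methoxymethoxy)phenyl]-6-{2-[4-(triisopropylsilyloxy)phenyl]ethyl}oxane (both anomers)
Conditions: PhSO2H, CaCl2, CH2Cl2, rt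
Reagents that add atoms: benzenesulfinic acid, O=S(O)c1ccccc1
Why: The weakly acidic sulfinic acid exchanges the anomeric hydroxyl for a sulfonyl group through the oxocarbenium ion (anomeric sulfone formation), giving a storable precursor that ionises under mild zinc or magnesium halide assistance; aryl acetals and silyl ethers should tolerate it.

Step 12
Reactants: 19 anomeric sulfone; 20 (4-bromophenoxy)triisopropylsilane
Product: 24 (2R,4R,6S)-4-[4-methoxy-2,6-bis(methoxymethoxy)phenyl]-2-[4-(triisopropylsilyloxy)phenyl]-6-{2-[4-(triisopropylsilyloxy)phenyl]ethyl}oxane, via Grignard reagent 21 (not isolated), via diarylzinc 22 (not isolated), via oxocarbenium ion 23 (not isolated)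
Conditions: 20, Mg, THF, 50 °C; ZnBr2 (0.5 equiv per 21), THF, rt; then 19, THF, rt; aq. NH4Cl
Reagents that add atoms: none
Why: The metal bromides assist loss of sulfinate to give oxocarbenium ion 23, whose favoured half-chair holds ring A at C-4 and the side chain at C-6 pseudo-equatorial, and the arylzinc then attacks C-2 along the axial trajectory through a chair-like transition state, so the new C-2 aryl group is set trans to both existing substituents under kinetic control (substitution of anomeric sulfones by organozinc reagents).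

Step 13
Reactants: 20 (4-bromophenoxy)triisopropylsilane; 25 N-methoxy-N-methylprop-2-enamide
Product: 26 (2E)-N-methoxy-N-methyl-3-[4-(triisopropylsilyloxy)phenyl]prop-2-enamide
Conditions: Pd(OAc)2 (3 mol%), P(o-tol)3 (6 mol%), Et3N, DMF, 100 °C
Reagents that add atoms: none
Why: Mizoroki–Heck reaction of the aryl bromide with the acrylamide; syn-carbopalladation and syn-β-hydride elimination give the (E)-alkene.

Step 14
Reactants: 24 2,4,6-trisubstituted oxane; 26 cinnamoyl N-methoxy-N-methylamide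
Product: 29 (2E)-1-{6-methoxy-2,4-bis(methoxymethoxy)-3-[(2R,4R,6S)-2-[4-(triisopropylsilyloxy)phenyl]-6-{2-[4-(triisopropylsilyloxy)phenyl]ethyl}oxan-4-yl]phenyl}-3-[4-(triisopropylsilyloxy)phenyl]prop-2-en-1-one, via aryllithium 27 (not isolated), via tetrahedral lithium adduct 28 (not isolated)
Conditions: n-BuLi, TMEDA, THF, −20 → 0 °C; then 26, −78 → 0 °C; aq. NH4Cl
Reagents that add atoms: none
Why: n-BuLi, held by the C-6' methoxy oxygen and a neighbouring acetal oxygen, removes the ring A proton between them (cooperative directed ortho-metalation) to give aryllithium 27, which adds to the amide carbonyl of 26 to form the N-methoxy-chelated tetrahedral adduct 28; this is stable until the quench, so the enone is released only on work-up and cannot react twice. The closest known reaction type is ortho-lithiation of resorcinol bis(alkoxymethyl) ethers followed by Weinreb ketone synthesis using an α,β-unsaturated N-methoxy-N-methylamide. No ring is closed and no stereocentre is formed; the three oxane stereocentres are remote from the carbanion and the (E)-alkene of 26 is carried through unchanged. Site selectivity is needed against lithiation ortho to the silyloxy groups and at the benzylic C-2–H: only the ring A hydrogens have two flanking oxygen donors, the bulky silyloxy groups do not direct, and C-1' and C-5' are exchanged by rotation about the C-3'–C-4 bond, so either lithiation leads to the same product. Addition to the carbonyl carbon in preference to the β-carbon is secured by the hard aryllithium and the chelating amide. Because the whole event runs under base, the axial C-2 aryl ether, which a Friedel–Crafts acid would ionise and epimerise, is not at risk.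

Step 15
Reactants: 29 protected chalcone
Product: 31 (2E)-1-{2,4-dihydroxy-6-methoxy-3-[(2R,4R,6S)-2-[4-(triisopropylsilyloxy)phenyl]-6-{2-[4-(triisopropylsilyloxy)phenyl]ethyl}oxan-4-yl]phenyl}-3-[4-(triisopropylsilyloxy)phenyl]prop-2-en-1-one, via bis(trimethylsilyl) ether 30 (not isolated)
Conditions: Me3SiOTf, 2,2'-bipyridyl, CH3CN, 0 °C → rt; then H2O, rt
Reagents that add atoms: none
Why: The silyl triflate activated by 2,2'-bipyridyl converts aryl methoxymethyl ethers into aryl trimethylsilyl ethers in a buffered, non-protic medium and water then hydrolyses these, so both acetals are removed without a free strong acid that could ionise the axial C-2 benzylic ether, whose aryl group is still held as the less donating silyl ether.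

Step 16
Reactants: 31 tris(silyl) ether of the target
Product: 32 (2E)-1-{2,4-dihydroxy-3-[(2R,4R,6S)-2-(4-hydroxyphenyl)-6-[2-(4-hydroxyphenyl)ethyl]oxan-4-yl]-6-methoxyphenyl}-3-(4-hydroxyphenyl)prop-2-en-1-one
Conditions: Bu4NF, AcOH, THF, 0 °C
Reagents that add atoms: none
Why: Fluoride cleaves the three aryl silyl ethers, and buffering by acetic acid keeps the 2'-hydroxychalcone from base-induced oxa-Michael closure to the flavanone and leaves the C-2 configuration and the (E)-alkene intact.

**Compound list**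

1 | methyl 3-(4-hydroxyphenyl)propanoate | COC(=O)CCc1ccc(O)cc1 | starting material
2 | methyl 3-[4-(triisopropylsilyloxy)phenyl]propanoate | COC(=O)CCc1ccc(O[Si](C(C)C)(C(C)C)C(C)C)cc1 | intermediate
3 | 3-[4-(triisopropylsilyloxy)phenyl]propanal | O=CCCc1ccc(O[Si](C(C)C)(C(C)C)C(C)C)cc1 | intermediate
4 | 2,2,6-trimethyl-4H-1,3-dioxin-4-one | CC1=CC(=O)OC(C)(C)O1 | starting material
5 | lithium dienolate of 4 (not isolated) | [Li]OC1=CC(=C)OC(C)(C)O1 | intermediate
6 | trimethyl[(2,2-dimethyl-6-methylidene-6H-1,3-dioxin-4-yl)oxy]silane | C=C1C=C(O[Si](C)(C)C)OC(C)(C)O1 | intermediate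
7 | trimethylsilyl ether of 8 (not isolated) | CC1(C)OC(=O)C=C(C[C@H](CCc2ccc(O[Si](C(C)C)(C(C)C)C(C)C)cc2)O[Si](C)(C)C)O1 | intermediate
8 | 6-[(2S)-2-hydroxy-4-{4-(triisopropylsilyloxy)phenyl}butyl]-2,2-dimethyl-4H-1,3-dioxin-4-one | CC1(C)OC(=O)C=C(C[C@H](CCc2ccc(O[Si](C(C)C)(C(C)C)C(C)C)cc2)O)O1 | intermediate
9 | acylketene, (5S)-5-hydroxy-3-oxo-7-[4-(triisopropylsilyloxy)phenyl]heptanoyl ketene form O=C=CH–C(=O)– (not isolated) | O=C=CC(=O)C[C@H](CCc1ccc(O[Si](C(C)C)(C(C)C)C(C)C)cc1)O | intermediate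
10 | (6S)-6-{2-[4-(triisopropylsilyloxy)phenyl]ethyl}oxane-2,4-dione (β-keto-δ-lactone, largely enolised) | O=C1CC(=O)C[C@H](CCc2ccc(O[Si](C(C)C)(C(C)C)C(C)C)cc2)O1 | intermediate
11 | (2S)-6-oxo-2-{2-[4-(triisopropylsilyloxy)phenyl]ethyl}-3,6-dihydro-2H-pyran-4-yl trifluoromethanesulfonate | O=C1C=C(OS(=O)(=O)C(F)(F)F)C[C@H](CCc2ccc(O[Si](C(C)C)(C(C)C)C(C)C)cc2)O1 | intermediate
12 | 5-methoxybenzene-1,3-diol (5-methoxyresorcinol) | COc1cc(O)cc(O)c1 | starting material
13 | 1-methoxy-3,5-bis(methoxymethoxy)benzene | COCOc1cc(OC)cc(OCOC)c1 | intermediate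
14 | [4-methoxy-2,6-bis(methoxymethoxy)phenyl]lithium (not isolated) | COCOc1cc(OC)cc(OCOC)c1[Li] | intermediate
15 | [4-methoxy-2,6-bis(methoxymethoxy)phenyl]zinc chloride (not isolated) | COCOc1cc(OC)cc(OCOC)c1[Zn]Cl | intermediate
16 | (6S)-4-[4-methoxy-2,6-bis(methoxymethoxy)phenyl]-6-{2-[4-(triisopropylsilyloxy)phenyl]ethyl}-5,6-dihydro-2H-pyran-2-one | O=C1C=C(c2c(OCOC)cc(OC)cc2OCOC)C[C@H](CCc2ccc(O[Si](C(C)C)(C(C)C)C(C)C)cc2)O1 | intermediate
17 | (4R,6S)-4-[4-methoxy-2,6-bis(methoxymethoxy)phenyl]-6-{2-[4-(triisopropylsilyloxy)phenyl]ethyl}oxan-2-one | COc1cc(OCOC)c([C@@H]2C[C@H](CCc3ccc(O[Si](C(C)C)(C(C)C)C(C)C)cc3)OC(=O)C2)c(OCOC)c1 | intermediate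
18 | (4R,6S)-4-[4-methoxy-2,6-bis(methoxymethoxy)phenyl]-6-{2-[4-(triisopropylsilyloxy)phenyl]ethyl}oxan-2-ol (both anomers) | COc1cc(OCOC)c([C@@H]2C[C@H](CCc3ccc(O[Si](C(C)C)(C(C)C)C(C)C)cc3)OC(O)C2)c(OCOC)c1 | intermediate
19 | (4R,6S)-2-(benzenesulfonyl)-4-[4-methoxy-2,6-bis(methoxymethoxy)phenyl]-6-{2-[4-(triisopropylsilyloxy)phenyl]ethyl}oxane (both anomers) | COc1cc(OCOC)c([C@@H]2C[C@H](CCc3ccc(O[Si](C(C)C)(C(C)C)C(C)C)cc3)OC(S(=O)(=O)c3ccccc3)C2)c(OCOC)c1 | intermediate
20 | (4-bromophenoxy)triisopropylsilane | CC(C)[Si](Oc1ccc(Br)cc1)(C(C)C)C(C)C | starting material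
21 | [4-(triisopropylsilyloxy)phenyl]magnesium bromide (not isolated) | CC(C)[Si](Oc1ccc([Mg]Br)cc1)(C(C)C)C(C)C | intermediate
22 | bis[4-(triisopropylsilyloxy)phenyl]zinc (not isolated) | CC(C)[Si](Oc1ccc([Zn]c2ccc(O[Si](C(C)C)(C(C)C)C(C)C)cc2)cc1)(C(C)C)C(C)C | intermediate
23 | 4,6-cis-disubstituted cyclic oxocarbenium ion from 19, ring A at C-4 and arylethyl at C-6 (not isolated) | COc1cc(OCOC)c([C@@H]2C[C@H](CCc3ccc(O[Si](C(C)C)(C(C)C)C(C)C)cc3)[O+]=CC2)c(OCOC)c1 | intermediate
24 | (2R,4R,6S)-4-[4-methoxy-2,6-bis(methoxymethoxy)phenyl]-2-[4-(triisopropylsilyloxy)phenyl]-6-{2-[4-(triisopropylsilyloxy)phenyl]ethyl}oxane | COc1cc(OCOC)c([C@@H]2C[C@H](CCc3ccc(O[Si](C(C)C)(C(C)C)C(C)C)cc3)O[C@@H](c3ccc(O[Si](C(C)C)(C(C)C)C(C)C)cc3)C2)c(OCOC)c1 | intermediate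
25 | N-methoxy-N-methylprop-2-enamide | C=CC(=O)N(C)OC | starting material
26 | (2E)-N-methoxy-N-methyl-3-[4-(triisopropylsilyloxy)phenyl]prop-2-enamide | CON(C)C(=O)/C=C/c1ccc(O[Si](C(C)C)(C(C)C)C(C)C)cc1 | intermediate
27 | aryllithium of 24, lithiated on ring A between the methoxy and one methoxymethoxy group (not isolated) | COc1cc(OCOC)c([C@@H]2C[C@H](CCc3ccc(O[Si](C(C)C)(C(C)C)C(C)C)cc3)O[C@@H](c3ccc(O[Si](C(C)C)(C(C)C)C(C)C)cc3)C2)c(OCOC)c1[Li] | intermediate
28 | tetrahedral lithium alkoxide formed from 27 and 26, carbinol carbon bearing OLi, N(OMe)Me, ring A and the (E)-styryl group (not isolated) | COc1cc(OCOC)c([C@@H]2C[C@H](CCc3ccc(O[Si](C(C)C)(C(C)C)C(C)C)cc3)O[C@@H](c3ccc(O[Si](C(C)C)(C(C)C)C(C)C)cc3)C2)c(OCOC)c1C(O[Li])(N(C)OC)/C=C/c1ccc(O[Si](C(C)C)(C(C)C)C(C)C)cc1 | intermediate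
29 | (2E)-1-{6-methoxy-2,4-bis(methoxymethoxy)-3-[(2R,4R,6S)-2-[4-(triisopropylsilyloxy)phenyl]-6-{2-[4-(triisopropylsilyloxy)phenyl]ethyl}oxan-4-yl]phenyl}-3-[4-(triisopropylsilyloxy)phenyl]prop-2-en-1-one | COc1cc(OCOC)c([C@@H]2C[C@H](CCc3ccc(O[Si](C(C)C)(C(C)C)C(C)C)cc3)O[C@@H](c3ccc(O[Si](C(C)C)(C(C)C)C(C)C)cc3)C2)c(OCOC)c1C(=O)/C=C/c1ccc(O[Si](C(C)C)(C(C)C)C(C)C)cc1 | intermediate
30 | 2',4'-bis(trimethylsilyl) ether of 31 (not isolated) | COc1cc(O[Si](C)(C)C)c([C@@H]2C[C@H](CCc3ccc(O[Si](C(C)C)(C(C)C)C(C)C)cc3)O[C@@H](c3ccc(O[Si](C(C)C)(C(C)C)C(C)C)cc3)C2)c(O[Si](C)(C)C)c1C(=O)/C=C/c1ccc(O[Si](C(C)C)(C(C)C)C(C)C)cc1 | intermediate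
31 | (2E)-1-{2,4-dihydroxy-6-methoxy-3-[(2R,4R,6S)-2-[4-(triisopropylsilyloxy)phenyl]-6-{2-[4-(triisopropylsilyloxy)phenyl]ethyl}oxan-4-yl]phenyl}-3-[4-(triisopropylsilyloxy)phenyl]prop-2-en-1-one | COc1cc(O)c([C@@H]2C[C@H](CCc3ccc(O[Si](C(C)C)(C(C)C)C(C)C)cc3)O[C@@H](c3ccc(O[Si](C(C)C)(C(C)C)C(C)C)cc3)C2)c(O)c1C(=O)/C=C/c1ccc(O[Si](C(C)C)(C(C)C)C(C)C)cc1 | intermediate
32 | (2E)-1-{2,4-dihydroxy-3-[(2R,4R,6S)-2-(4-hydroxyphenyl)-6-[2-(4-hydroxyphenyl)ethyl]oxan-4-yl]-6-methoxyphenyl}-3-(4-hydroxyphenyl)prop-2-en-1-one | COc1cc(O)c([C@@H]2C[C@H](CCc3ccc(O)cc3)O[C@@H](c3ccc(O)cc3)C2)c(O)c1C(=O)/C=C/c1ccc(O)cc1 | target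

**Count and risks**

Total steps: 16. Longest linear sequence: 13 steps (1, 2, 4, 5, 6, 8, 9, 10, 11, 12, 14, 15, 16).

Most likely to fail, step 14: the base may deprotonate elsewhere (ortho to a silyloxy group, or at the benzylic C-2–H with ring opening), or the hindered aryllithium may add too slowly so that base-induced loss of the N-methoxy group from the amide wins. The fallback sets out from 24 and 26 and returns at 29. Oxane 24 is brominated on its far more electron-rich ring A (NBS, CH2Cl2, −40 °C; both free positions are equivalent) to give the aryl bromide F1. Amide 26 is reduced (i-Bu2AlH, THF, −78 °C) to (2E)-3-[4-(triisopropylsilyloxy)phenyl]prop-2-enal F2. Bromine–lithium exchange on F1 (t-BuLi, Et2O, −78 °C) outruns any deprotonation, and the aryllithium adds to the unhindered aldehyde carbonyl to give the allylic alcohol F3. MnO2 in CH2Cl2 then oxidises this doubly activated alcohol to 29.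

Second, step 12: the kinetic 2,6-trans selectivity may be lost through reversible ionisation of the new benzylic C-2–O bond under the metal halides (drift to the all-equatorial isomer), or the oxocarbenium ion may lose a proton to give the dihydropyran. The fallback sets out from 18 and returns at 24 and avoids a cation altogether. Lactol 18 is acetylated (Ac2O, pyridine, DMAP) to the anomeric acetate F4, which Me3SiBr (CH2Cl2, 0 °C) converts into the anomeric bromide F5. F5 is coupled with Grignard reagent 21 under Co(acac)3/TMEDA catalysis (THF, 0 °C). The C-2–aryl bond is then formed from an anomeric radical, which reacts on its axial lobe, so the same 2,6-trans product 24 is expected.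

Third, step 15: the hindered 4'-acetal may cleave too slowly, or the silyl triflate/pyridine pair may add to the enone and the freed 2'-phenol may close onto it to give the flavanone. The fallback sets out from 24 and returns at 32 by removing the acetals before the chain is joined and using silyl protection throughout. Treatment of 24 with Me3SiOTf/2,2'-bipyridyl then water gives the ring A diol F6, and t-BuMe2SiOTf/2,6-lutidine gives the bis(silyl ether) F7. NBS gives the ring A bromide F8. Bromine–lithium exchange (t-BuLi, Et2O, −78 °C, kept cold to prevent oxygen-to-carbon silyl migration) and addition to 26 give the pentasilyl chalcone F9. Bu4NF/AcOH then frees all five phenols in one fluoride step to give 32.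

**Further compounds**

F1 | step 14 | (2R,4R,6S)-4-[3-bromo-4-methoxy-2,6-bis(methoxymethoxy)phenyl]-2-[4-(triisopropylsilyloxy)phenyl]-6-{2-[4-(triisopropylsilyloxy)phenyl]ethyl}oxane | COc1cc(OCOC)c([C@@H]2C[C@H](CCc3ccc(O[Si](C(C)C)(C(C)C)C(C)C)cc3)O[C@@H](c3ccc(O[Si](C(C)C)(C(C)C)C(C)C)cc3)C2)c(OCOC)c1Br
F2 | step 14 | (2E)-3-[4-(triisopropylsilyloxy)phenyl]prop-2-enal | O=C/C=C/c1ccc(O[Si](C(C)C)(C(C)C)C(C)C)cc1
F3 | step 14 | (2E)-1-{6-methoxy-2,4-bis(methoxymethoxy)-3-[(2R,4R,6S)-2-[4-(triisopropylsilyloxy)phenyl]-6-{2-[4-(triisopropylsilyloxy)phenyl]ethyl}oxan-4-yl]phenyl}-3-[4-(triisopropylsilyloxy)phenyl]prop-2-en-1-ol (both carbinol epimers) | COc1cc(OCOC)c([C@@H]2C[C@H](CCc3ccc(O[Si](C(C)C)(C(C)C)C(C)C)cc3)O[C@@H](c3ccc(O[Si](C(C)C)(C(C)C)C(C)C)cc3)C2)c(OCOC)c1C(O)/C=C/c1ccc(O[Si](C(C)C)(C(C)C)C(C)C)cc1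
F4 | step 12 | (4R,6S)-4-[4-methoxy-2,6-bis(methoxymethoxy)phenyl]-6-{2-[4-(triisopropylsilyloxy)phenyl]ethyl}oxan-2-yl acetate (both anomers) | COc1cc(OCOC)c([C@@H]2C[C@H](CCc3ccc(O[Si](C(C)C)(C(C)C)C(C)C)cc3)OC(OC(C)=O)C2)c(OCOC)c1
F5 | step 12 | (4R,6S)-2-bromo-4-[4-methoxy-2,6-bis(methoxymethoxy)phenyl]-6-{2-[4-(triisopropylsilyloxy)phenyl]ethyl}oxane (both anomers) | COc1cc(OCOC)c([C@@H]2C[C@H](CCc3ccc(O[Si](C(C)C)(C(C)C)C(C)C)cc3)OC(Br)C2)c(OCOC)c1
F6 | step 15 | 5-methoxy-2-[(2R,4R,6S)-2-[4-(triisopropylsilyloxy)phenyl]-6-{2-[4-(triisopropylsilyloxy)phenyl]ethyl}oxan-4-yl]benzene-1,3-diol | COc1cc(O)c([C@@H]2C[C@H](CCc3ccc(O[Si](C(C)C)(C(C)C)C(C)C)cc3)O[C@@H](c3ccc(O[Si](C(C)C)(C(C)C)C(C)C)cc3)C2)c(O)c1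
F7 | step 15 | (2R,4R,6S)-4-[2,6-bis(tert-butyldimethylsilyloxy)-4-methoxyphenyl]-2-[4-(triisopropylsilyloxy)phenyl]-6-{2-[4-(triisopropylsilyloxy)phenyl]ethyl}oxane | COc1cc(O[Si](C)(C)C(C)(C)C)c([C@@H]2C[C@H](CCc3ccc(O[Si](C(C)C)(C(C)C)C(C)C)cc3)O[C@@H](c3ccc(O[Si](C(C)C)(C(C)C)C(C)C)cc3)C2)c(O[Si](C)(C)C(C)(C)C)c1
F8 | step 15 | (2R,4R,6S)-4-[3-bromo-2,6-bis(tert-butyldimethylsilyloxy)-4-methoxyphenyl]-2-[4-(triisopropylsilyloxy)phenyl]-6-{2-[4-(triisopropylsilyloxy)phenyl]ethyl}oxane | COc1cc(O[Si](C)(C)C(C)(C)C)c([C@@H]2C[C@H](CCc3ccc(O[Si](C(C)C)(C(C)C)C(C)C)cc3)O[C@@H](c3ccc(O[Si](C(C)C)(C(C)C)C(C)C)cc3)C2)c(O[Si](C)(C)C(C)(C)C)c1Br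
F9 | step 15 | (2E)-1-{2,4-bis(tert-butyldimethylsilyloxy)-6-methoxy-3-[(2R,4R,6S)-2-[4-(triisopropylsilyloxy)phenyl]-6-{2-[4-(triisopropylsilyloxy)phenyl]ethyl}oxan-4-yl]phenyl}-3-[4-(triisopropylsilyloxy)phenyl]prop-2-en-1-one | COc1cc(O[Si](C)(C)C(C)(C)C)c([C@@H]2C[C@H](CCc3ccc(O[Si](C(C)C)(C(C)C)C(C)C)cc3)O[C@@H](c3ccc(O[Si](C(C)C)(C(C)C)C(C)C)cc3)C2)c(O[Si](C)(C)C(C)(C)C)c1C(=O)/C=C/c1ccc(O[Si](C(C)C)(C(C)C)C(C)C)cc1
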